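Read the plateau off the readings before you build anything.

in all of them: Q 3.7 µM

|  | E | J | remark | time |
|---|---|---|---|---|
| birch | 0.50 mM | 0.35 mM | run made earlier |  |
| elm | 0.70 mM | 0.35 mM | run made earlier |  |
| oak | 1.1 mM | 0.35 mM | run made earlier |  |
| theta | 0.50 mM | 0.350 mM | a single well-mixed tank run continuously and read at steady state, 4.0 min in it on average |  |
| zeta | 0.50 mM (fed, over 2.00 min) | 0.350 mM | all but E at the start; E goes in evenly over 2.00 min, the run ends at 4.0 min | 4.0 min |
| gamma | 0.50 mM | 0.350 mM (fed, over 2.00 min) | all but J at the start; J goes in evenly over 2.00 min, the run ends at 4.0 min | 4.0 min |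
| eta | 0.50 mM | 0.350 mM | everything together in a closed stirred flask, run for 4.0 min | 4.0 min |

- birch (time / min: L / %): 0.200: 31.6; 0.333: 41.4; 0.417: 45.9; 0.667: 43.9; 1.00: 43.0; 1.50: 42.9; 2.50: 43.2
- elm (time / min: L / %): 0.200: 26.8; 0.333: 33.4; 0.417: 33.4; 0.667: 30.4; 1.00: 29.9; 1.50: 30.7; 2.50: 29.9
- oak (time / min: L / %): 0.200: 20.3; 0.333: 21.2; 0.417: 21.6; 0.667: 18.9; 1.00: 19.8; 1.50: 19.9; 2.50: 19.7

(readings scatter by 0.5 percentage points)

- the stated concentrations are those of everything mixed, before any reaction; amounts are the same in each set-up
- the feed brings no volume worth counting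
- the earlier runs were made in a closed, stirred flask

* the set-up with the highest amount of L at the outlet or at the end, in percent of the E put in ("none" if the first two lie within 2 percentage points) (theta / zeta / gamma / eta / none)
* amount of L at the outlet or at the end, in percent of the E put in, theta
* amount of L at the outlet or at the end, in percent of the E put in, zeta
* amount of L at the outlet or at the end, in percent of the E put in, gamma
* amount of L at the outlet or at the end, in percent of the E put in, eta

E rises from 0.50 mM to 1.1 mM at the same J, and it stands above J even at its lowest. Yet the last L readings come to 0.216 mM, 0.209 mM and 0.217 mM. So I read J as the limiting reagent and carry one number: the mean of these amounts over the J charged, 61.1%, which I call the plateau share, the L standing late per J put in.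

The birch readings peak at 0.417 min and read level by 1.00 min. Eta runs longer than that, and zeta and gamma still have 2.00 min after their feeds, which is also longer. So I commit to the plateau share times J over E, 42.8%, for eta, zeta and gamma, and to no more than that for theta, with its 4.0 min on average. That makes the best none.

The forecast gives 40% for theta, 43% for zeta, gamma and eta alike, and best none, holding that “J, the common fixed charge, limits L”.

The flask gives 41.6% for theta, 42.5% for zeta, 42.5% for gamma and 42.5% for eta, so the best is none.

    J + Q → X (k = 1.90 × 10⁵ L mol⁻¹ s⁻¹)
    E + X ⇌ Z (K = 4480 L mol⁻¹, k = 28400 L mol⁻¹ s⁻¹)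
    Z → Q + L (k = 14.2 s⁻¹)
    Q + L → D (k = 99.0 L mol⁻¹ s⁻¹)
    L ⇌ G (K = 0.630, k = 0.0534 s⁻¹)

Eta ends with 30.0% of its E left, so 0.350 mM of E has reacted, about the J charged. I carry the plateau share to zeta with J raised to 0.391 mM, where it gives 47.8%. That flask stands 5 points from the 42.5% of zeta.

The earlier runs and the new flask come from a simulation for substances that don't exist; the scatter is artificial.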